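**Retrosynthetic overview**
1. Target 21 ⇐ tri-angelate 20 by a catalyst-controlled Shi epoxidation of the prenyl alkene (sets C10, last step).
2. 20 ⇐ epoxy-dione 17: angelate opens the C3–C4 oxirane at C3 (trans-diaxial), then hydroxyl-directed reduction of C2=O. 17 ⇐ epoxy ketone 13 by C6 oxygenation/acylation and ketal hydrolysis.
3. 13 ⇐ enone 10 by Luche reduction, hydroxyl-directed epoxidation and re-oxidation; this puts the oxirane cis to the side chain, the face a direct Weitz–Scheffer epoxidation would not give.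
4. 10 ⇐ enal 4 by organocatalytic prenylboration (C8) and acylation. 4 ⇐ quinone monoketal 2 + acrolein by an organocatalytic enantioselective cross-Rauhut–Currier reaction (first stereocenter C1, C1–C7 bond).
5. Ring order: the carbocycle comes from 4-methoxy-2-methylphenol by oxidative dearomatization; the ring oxirane is made and opened on the way; the side-chain oxirane is formed last.

Assumption and convention: locants follow the target (C1 ring carbon bearing the side chain, C2 CHOH, C3 CHOAng, C4 C(CH3)OH, C5 C=O, C6 CHOAng, C7 =CH2 carbon, C8 CHOAng, C9, C10–C11 oxirane), Ang = (Z)-2-methylbut-2-enoyl, and the catalysts of steps 2, 3 and 12 are used as the enantiomers that deliver the configurations given.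

**Step 1**
Reactants: 1 4-methoxy-2-methylphenol
Product: 2 4,4-dimethoxy-2-methylcyclohexa-2,5-dien-1-one
Conditions: PhI(OAc)2 (1.1 equiv), MeOH, 0 °C
Reagents that add atoms: methanol (SMILES: CO)
Why: Hypervalent-iodine oxidative dearomatization of a para-methoxyphenol in methanol gives the achiral quinone monoketal, which already holds the C5 ketone, the masked C2 ketone, the C4 methyl group and both ring alkenes.

**Step 2**
Reactants: 2 4,4-dimethoxy-2-methylcyclohexa-2,5-dien-1-one; 3 acrolein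
Product: 4 2-[(1R)-2,2-dimethoxy-4-methyl-5-oxocyclohex-3-en-1-yl]prop-2-enal
Conditions: enantiopure 1-[3,5-bis(trifluoromethyl)phenyl]-3-[1-(diphenylphosphanyl)-3-methylbutan-2-yl]thiourea (10 mol%), 2-naphthol (20 mol%), 3 (1.5 equiv, slow addition), CHCl3, −20 °C
Reagents that add atoms: none
Why: Proposed new method: an enantioselective intermolecular cross-Rauhut–Currier reaction in which the chiral phosphine adds to acrolein, the thiourea-bound phosphonium enolate attacks the β-carbon of the unmethylated enone of 2 (the α-methyl enone is less electrophilic and more hindered) on one enantiotopic face, and proton transfer with β-elimination of the phosphine releases the α-branched enal with the (1R) centre; the closest known chemistry is the chiral-phosphine-catalysed intermolecular cross-Rauhut–Currier reaction of vinyl ketones with ene-diones and para-quinone methides, the intramolecular Rauhut–Currier desymmetrization of 4,4-disubstituted cyclohexadienones and the aza-Morita–Baylis–Hillman reaction of acrolein.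

**Step 3**
Reactants: 4 2-[(1R)-2,2-dimethoxy-4-methyl-5-oxocyclohex-3-en-1-yl]prop-2-enal; 5 4,4,5,5-tetramethyl-2-(2-methylbut-3-en-2-yl)-1,3,2-dioxaborolane
Product: 7 (3S)-2-[(1R)-2,2-dimethoxy-4-methyl-5-oxocyclohex-3-en-1-yl]-6-methylhepta-1,5-dien-3-ol, via borate ester 6 (not isolated)
Conditions: (S)-3,3'-bis(2,4,6-triisopropylphenyl)-1,1'-binaphthyl-2,2'-diyl hydrogen phosphate (5 mol%), 5 (1.5 equiv), 4 Å MS, toluene, −30→0 °C; aq. NaHCO3 work-up
Reagents that add atoms: none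
Why: Chiral phosphoric acid-catalysed allylboration through a closed chair transition state with allylic transposition, so the tertiary boronate delivers the linear prenyl group to the aldehyde only (ketone and ketal untouched), and the catalyst selects the aldehyde face to set (8S).

**Step 4**
Reactants: 7 (3S)-2-[(1R)-2,2-dimethoxy-4-methyl-5-oxocyclohex-3-en-1-yl]-6-methylhepta-1,5-dien-3-ol; 8 angelic anhydride
Product: 10 (3S)-2-[(1R)-2,2-dimethoxy-4-methyl-5-oxocyclohex-3-en-1-yl]-6-methylhepta-1,5-dien-3-yl (2Z)-2-methylbut-2-enoate, via lithium alkoxide 9 (not isolated)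
Conditions: LiN(SiMe3)2 (1.05 equiv), THF, −78 °C; then 8 (1.3 equiv), −78→−20 °C
Reagents that add atoms: none
Why: Acylation of the lithium alkoxide with the anhydride, without a nucleophilic catalyst, installs the C8 angelate without Z→E isomerization and removes the only hydroxyl that could misdirect step 6.

**Step 5**
Reactants: 10 (3S)-2-[(1R)-2,2-dimethoxy-4-methyl-5-oxocyclohex-3-en-1-yl]-6-methylhepta-1,5-dien-3-yl (2Z)-2-methylbut-2-enoate
Product: 11 (3S)-2-[(1R,5R)-5-hydroxy-2,2-dimethoxy-4-methylcyclohex-3-en-1-yl]-6-methylhepta-1,5-dien-3-yl (2Z)-2-methylbut-2-enoate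
Conditions: NaBH4, CeCl3·7H2O, MeOH, −78 °C
Reagents that add atoms: none
Why: Luche 1,2-reduction of the enone, with hydride entering from the face opposite the C1 side chain as in carvone → cis-carveol, gives the C5 alcohol cis to the side chain; the ester and ketal are inert.

**Step 6**
Reactants: 11 (3S)-2-[(1R,5R)-5-hydroxy-2,2-dimethoxy-4-methylcyclohex-3-en-1-yl]-6-methylhepta-1,5-dien-3-yl (2Z)-2-methylbut-2-enoate
Product: 12 (3S)-2-[(1R,3R,4R,5R)-3,4-epoxy-5-hydroxy-2,2-dimethoxy-4-methylcyclohexyl]-6-methylhepta-1,5-dien-3-yl (2Z)-2-methylbut-2-enoate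
Conditions: VO(acac)2 (5 mol%), t-BuOOH (1.5 equiv), CH2Cl2, 0 °C→rt
Reagents that add atoms: tert-butyl hydroperoxide (SMILES: CC(C)(C)OO)
Why: Hydroxyl-directed vanadium-catalysed epoxidation delivers oxygen syn to the C5 hydroxyl, so the oxirane forms cis to the side chain, while the prenyl, 1,1-disubstituted and enoate alkenes, which have no free allylic hydroxyl, are left alone.

**Step 7**
Reactants: 12 (3S)-2-[(1R,3R,4R,5R)-3,4-epoxy-5-hydroxy-2,2-dimethoxy-4-methylcyclohexyl]-6-methylhepta-1,5-dien-3-yl (2Z)-2-methylbut-2-enoate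
Product: 13 (3S)-2-[(1R,3R,4S)-3,4-epoxy-2,2-dimethoxy-4-methyl-5-oxocyclohexyl]-6-methylhepta-1,5-dien-3-yl (2Z)-2-methylbut-2-enoate
Conditions: Dess–Martin periodinane, pyridine, CH2Cl2, 0 °C→rt
Reagents that add atoms: none
Why: Dess–Martin oxidation of the only free (secondary) alcohol under buffered conditions returns the C5 ketone without touching the oxirane, ketal or alkenes; no stereocenter changes.

**Step 8**
Reactants: 13 (3S)-2-[(1R,3R,4S)-3,4-epoxy-2,2-dimethoxy-4-methyl-5-oxocyclohexyl]-6-methylhepta-1,5-dien-3-yl (2Z)-2-methylbut-2-enoate; 8 angelic anhydride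
Product: 16 (3S)-2-[(1S,3R,4S,6S)-3,4-epoxy-2,2-dimethoxy-4-methyl-6-[(2Z)-2-methylbut-2-enoyloxy]-5-oxocyclohexyl]-6-methylhepta-1,5-dien-3-yl (2Z)-2-methylbut-2-enoate, via lithium enolate 14 (not isolated), via lithium alkoxide 15 (not isolated)
Conditions: LiN(SiMe3)2 (1.1 equiv), THF, −78 °C; 2-(phenylsulfonyl)-3-phenyloxaziridine (1.3 equiv); then 8 (2 equiv), −78→−30 °C
Reagents that add atoms: 2-(phenylsulfonyl)-3-phenyloxaziridine (SMILES: O=S(=O)(c1ccccc1)N1OC1c1ccccc1)
Why: The ketone can enolize only toward C6 because C4 is fully substituted, Davis oxaziridine hydroxylation of the enolate occurs anti to the adjacent C1 side chain to give the 6-oxygen trans to it, and the resulting lithium alkoxide is acylated in the same pot.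

**Step 9**
Reactants: 16 (3S)-2-[(1S,3R,4S,6S)-3,4-epoxy-2,2-dimethoxy-4-methyl-6-[(2Z)-2-methylbut-2-enoyloxy]-5-oxocyclohexyl]-6-methylhepta-1,5-dien-3-yl (2Z)-2-methylbut-2-enoate
Product: 17 (3S)-2-[(1S,3R,4S,6S)-3,4-epoxy-4-methyl-6-[(2Z)-2-methylbut-2-enoyloxy]-2,5-dioxocyclohexyl]-6-methylhepta-1,5-dien-3-yl (2Z)-2-methylbut-2-enoate
Conditions: TsOH·H2O (10 mol%), acetone/H2O 10:1, 0 °C→rt; crude product used at once
Reagents that add atoms: water (SMILES: O)
Why: Mild acid-catalysed hydrolysis of the dimethyl ketal, the usual way to unmask epoxy quinone monoketals, frees the C2 ketone while the acid-resistant α,β-epoxy ketone and the esters survive; no base is present that could eliminate the C6 ester.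

**Step 10**
Reactants: 17 (3S)-2-[(1S,3R,4S,6S)-3,4-epoxy-4-methyl-6-[(2Z)-2-methylbut-2-enoyloxy]-2,5-dioxocyclohexyl]-6-methylhepta-1,5-dien-3-yl (2Z)-2-methylbut-2-enoate; 18 angelic acid
Product: 19 (3S)-2-[(1S,3S,4S,6S)-4-hydroxy-4-methyl-3,6-bis[(2Z)-2-methylbut-2-enoyloxy]-2,5-dioxocyclohexyl]-6-methylhepta-1,5-dien-3-yl (2Z)-2-methylbut-2-enoate
Conditions: 18 (5 equiv), cesium (Z)-2-methylbut-2-enoate (0.3 equiv), MeCN, 40 °C
Reagents that add atoms: none
Why: SN2 epoxide opening by the carboxylate at C3, which is secondary, activated by the new C2 carbonyl and the site of trans-diaxial (Fürst–Plattner) attack, proceeds with inversion to put the angelate on the face opposite the side chain and leaves the tertiary C4–O bond as the free alcohol.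

**Step 11**
Reactants: 19 (3S)-2-[(1S,3S,4S,6S)-4-hydroxy-4-methyl-3,6-bis[(2Z)-2-methylbut-2-enoyloxy]-2,5-dioxocyclohexyl]-6-methylhepta-1,5-dien-3-yl (2Z)-2-methylbut-2-enoate
Product: 20 (3S)-2-[(1R,2R,3R,4S,6S)-2,4-dihydroxy-4-methyl-3,6-bis[(2Z)-2-methylbut-2-enoyloxy]-5-oxocyclohexyl]-6-methylhepta-1,5-dien-3-yl (2Z)-2-methylbut-2-enoate
Conditions: Me4NBH(OAc)3 (3 equiv), MeCN/AcOH 1:1, −30 °C
Reagents that add atoms: none
Why: Evans–Saksena hydroxyl-directed reduction: the axial C4 hydroxyl binds the borohydride and delivers hydride to the β-positioned C2 carbonyl through a six-membered transition state (also the face anti to the axial C3 ester), giving the C2 alcohol 1,3-anti to C4-OH, while the hindered C5 ketone and the esters are untouched.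

**Step 12**
Reactants: 20 (3S)-2-[(1R,2R,3R,4S,6S)-2,4-dihydroxy-4-methyl-3,6-bis[(2Z)-2-methylbut-2-enoyloxy]-5-oxocyclohexyl]-6-methylhepta-1,5-dien-3-yl (2Z)-2-methylbut-2-enoate
Product: 21 (2S)-1-[(2S)-3,3-dimethyloxiran-2-yl]-3-[(1R,2R,3R,4S,6S)-2,4-dihydroxy-4-methyl-3,6-bis[(2Z)-2-methylbut-2-enoyloxy]-5-oxocyclohexyl]but-3-en-2-yl (2Z)-2-methylbut-2-enoate (CNP0145026.1)
Conditions: L-fructose-derived Shi ketone (enantiomer of the usual D-fructose-derived catalyst, 30 mol%), KHSO5 (as 2KHSO5·KHSO4·K2SO4), K2CO3, Bu4NHSO4 (cat.), Na2B4O7 buffer (pH about 9.5), MeCN/dimethoxymethane/H2O, 0 °C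
Reagents that add atoms: potassium peroxymonosulfate (SMILES: [K+].[O-]S(=O)(=O)OO)
Why: Shi epoxidation: the chiral dioxirane oxidises only the electron-rich trisubstituted prenyl alkene (the three enoates and the 1,1-disubstituted allylic alkene are far less reactive) through a spiro transition state, and this catalyst enantiomer sets the (10S) oxirane under catalyst control.

**Compound list**
1 | 4-methoxy-2-methylphenol | Cc1cc(OC)ccc1O | starting material
2 | 4,4-dimethoxy-2-methylcyclohexa-2,5-dien-1-one | COC1(OC)C=CC(=O)C(C)=C1 | intermediate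
3 | acrolein (prop-2-enal) | C=CC=O | starting material
4 | 2-[(1R)-2,2-dimethoxy-4-methyl-5-oxocyclohex-3-en-1-yl]prop-2-enal | C=C([C@@H]1C(OC)(OC)C=C(C)C(=O)C1)C=O | intermediate
5 | 4,4,5,5-tetramethyl-2-(2-methylbut-3-en-2-yl)-1,3,2-dioxaborolane | C=CC(C)(C)B1OC(C)(C)C(C)(C)O1 | starting material
6 | pinacol borate ester of alcohol 7 (O–B bond at C8) | C=C([C@@H]1C(OC)(OC)C=C(C)C(=O)C1)[C@H](CC=C(C)C)OB1OC(C)(C)C(C)(C)O1 | intermediate
7 | (3S)-2-[(1R)-2,2-dimethoxy-4-methyl-5-oxocyclohex-3-en-1-yl]-6-methylhepta-1,5-dien-3-ol | C=C([C@@H]1C(OC)(OC)C=C(C)C(=O)C1)[C@H](CC=C(C)C)O | intermediate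
8 | angelic anhydride, (2Z)-2-methylbut-2-enoic anhydride | C/C=C(/C)C(=O)OC(=O)/C(C)=C\C | starting material
9 | lithium alkoxide of alcohol 7 | C=C([C@@H]1C(OC)(OC)C=C(C)C(=O)C1)[C@H](CC=C(C)C)O[Li] | intermediate
10 | (3S)-2-[(1R)-2,2-dimethoxy-4-methyl-5-oxocyclohex-3-en-1-yl]-6-methylhepta-1,5-dien-3-yl (2Z)-2-methylbut-2-enoate | C=C([C@@H]1C(OC)(OC)C=C(C)C(=O)C1)[C@H](CC=C(C)C)OC(=O)/C(C)=C\C | intermediate
11 | (3S)-2-[(1R,5R)-5-hydroxy-2,2-dimethoxy-4-methylcyclohex-3-en-1-yl]-6-methylhepta-1,5-dien-3-yl (2Z)-2-methylbut-2-enoate (5-OH cis to the side chain) | C=C([C@@H]1C(OC)(OC)C=C(C)[C@H](O)C1)[C@H](CC=C(C)C)OC(=O)/C(C)=C\C | intermediate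
12 | (3S)-2-[(1R,3R,4R,5R)-3,4-epoxy-5-hydroxy-2,2-dimethoxy-4-methylcyclohexyl]-6-methylhepta-1,5-dien-3-yl (2Z)-2-methylbut-2-enoate (oxirane oxygen and 5-OH cis to the side chain) | C=C([C@@H]1C(OC)(OC)[C@@H]2O[C@]2(C)[C@H](O)C1)[C@H](CC=C(C)C)OC(=O)/C(C)=C\C | intermediate
13 | (3S)-2-[(1R,3R,4S)-3,4-epoxy-2,2-dimethoxy-4-methyl-5-oxocyclohexyl]-6-methylhepta-1,5-dien-3-yl (2Z)-2-methylbut-2-enoate | C=C([C@@H]1C(OC)(OC)[C@@H]2O[C@]2(C)C(=O)C1)[C@H](CC=C(C)C)OC(=O)/C(C)=C\C | intermediate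
14 | lithium C5–C6 enolate of ketone 13 | C=C([C@@H]1C(OC)(OC)[C@@H]2O[C@]2(C)C(O[Li])=C1)[C@H](CC=C(C)C)OC(=O)/C(C)=C\C | intermediate
15 | lithium alkoxide of the 6-hydroxy derivative of 13 (6-O trans to the side chain) | C=C([C@@H]1C(OC)(OC)[C@@H]2O[C@]2(C)C(=O)[C@H]1O[Li])[C@H](CC=C(C)C)OC(=O)/C(C)=C\C | intermediate
16 | (3S)-2-[(1S,3R,4S,6S)-3,4-epoxy-2,2-dimethoxy-4-methyl-6-[(2Z)-2-methylbut-2-enoyloxy]-5-oxocyclohexyl]-6-methylhepta-1,5-dien-3-yl (2Z)-2-methylbut-2-enoate | C=C([C@@H]1C(OC)(OC)[C@@H]2O[C@]2(C)C(=O)[C@H]1OC(=O)/C(C)=C\C)[C@H](CC=C(C)C)OC(=O)/C(C)=C\C | intermediate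
17 | (3S)-2-[(1S,3R,4S,6S)-3,4-epoxy-4-methyl-6-[(2Z)-2-methylbut-2-enoyloxy]-2,5-dioxocyclohexyl]-6-methylhepta-1,5-dien-3-yl (2Z)-2-methylbut-2-enoate | C=C([C@@H]1C(=O)[C@@H]2O[C@]2(C)C(=O)[C@H]1OC(=O)/C(C)=C\C)[C@H](CC=C(C)C)OC(=O)/C(C)=C\C | intermediate
18 | angelic acid, (2Z)-2-methylbut-2-enoic acid | C/C=C(/C)C(=O)O | starting material
19 | (3S)-2-[(1S,3S,4S,6S)-4-hydroxy-4-methyl-3,6-bis[(2Z)-2-methylbut-2-enoyloxy]-2,5-dioxocyclohexyl]-6-methylhepta-1,5-dien-3-yl (2Z)-2-methylbut-2-enoate | C=C([C@@H]1C(=O)[C@@H](OC(=O)/C(C)=C\C)[C@](C)(O)C(=O)[C@H]1OC(=O)/C(C)=C\C)[C@H](CC=C(C)C)OC(=O)/C(C)=C\C | intermediate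
20 | (3S)-2-[(1R,2R,3R,4S,6S)-2,4-dihydroxy-4-methyl-3,6-bis[(2Z)-2-methylbut-2-enoyloxy]-5-oxocyclohexyl]-6-methylhepta-1,5-dien-3-yl (2Z)-2-methylbut-2-enoate | C=C([C@@H]1[C@@H](O)[C@@H](OC(=O)/C(C)=C\C)[C@](C)(O)C(=O)[C@H]1OC(=O)/C(C)=C\C)[C@H](CC=C(C)C)OC(=O)/C(C)=C\C | intermediate
21 | (2S)-1-[(2S)-3,3-dimethyloxiran-2-yl]-3-[(1R,2R,3R,4S,6S)-2,4-dihydroxy-4-methyl-3,6-bis[(2Z)-2-methylbut-2-enoyloxy]-5-oxocyclohexyl]but-3-en-2-yl (2Z)-2-methylbut-2-enoate, CNP0145026.1 | C=C([C@@H]1[C@@H](O)[C@@H](OC(=O)/C(C)=C\C)[C@](C)(O)C(=O)[C@H]1OC(=O)/C(C)=C\C)[C@H](C[C@@H]1OC1(C)C)OC(=O)/C(C)=C\C | target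

**Step count and risks**
Total steps: 12. Longest linear sequence: 12 (fully linear from 1; compounds 3, 5, 8 and 18 are purchased).

The three steps most likely to fail:

Step 2 (the proposed cross-Rauhut–Currier reaction; acrolein oligomerization, low turnover or low enantioselectivity). The fallback sets out from 2 and comes back at 4 and uses known chemistry. A rhodium/chiral-diene-catalysed asymmetric conjugate addition (Hayashi–Miyaura type; [RhCl(C2H4)2]2, (R,R)-2,5-diphenylbicyclo[2.2.2]octa-2,5-diene or its enantiomer, aq. KOH, dioxane, 40 °C) of the known alkenyl boronate 2-[3-(tert-butyldimethylsilyloxy)prop-1-en-2-yl]-4,4,5,5-tetramethyl-1,3,2-dioxaborolane to the less substituted enone of 2 gives the silyl ether (5R)-5-[3-(tert-butyldimethylsilyloxy)prop-1-en-2-yl]-4,4-dimethoxy-2-methylcyclohex-2-en-1-one F1. Bu4NF in THF then frees the allylic alcohol (5R)-5-(3-hydroxyprop-1-en-2-yl)-4,4-dimethoxy-2-methylcyclohex-2-en-1-one F2, and MnO2 in CH2Cl2 oxidises this primary allylic alcohol to enal 4.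

Step 3 (the tertiary, α,α-disubstituted allyl boronate may react slowly or with lower enantioselectivity than the parent reagent). The fallback sets out from 4 and comes back at 7. Allylboration of 4 with allylboronic acid pinacol ester under the same chiral phosphoric acid (the parent case of this catalysis) gives the homoallylic alcohol (3S)-2-[(1R)-2,2-dimethoxy-4-methyl-5-oxocyclohex-3-en-1-yl]hexa-1,5-dien-3-ol F3. Its terminal vinyl group is then converted into the prenyl terminus by cross-metathesis with 2-methylbut-2-ene (second-generation Grubbs catalyst, CH2Cl2, 40 °C), which gives 7.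

Step 10 (the carboxylate buffer may trigger β-elimination of the C6 ester from the base-labile dione 17, or the opening may be slow). The fallback sets out from 17 and comes back at 19 and avoids any base. The oxirane is opened with water under acid catalysis (HClO4 cat., THF/H2O, 0 °C; same C3 regiochemistry and inversion) to the diol (3S)-2-[(1S,3S,4S,6S)-3,4-dihydroxy-4-methyl-6-[(2Z)-2-methylbut-2-enoyloxy]-2,5-dioxocyclohexyl]-6-methylhepta-1,5-dien-3-yl (2Z)-2-methylbut-2-enoate F4. The secondary C3 hydroxyl of F4 is then esterified in preference to the tertiary C4 hydroxyl with angelic anhydride 8 under Lewis-acid catalysis (Sc(OTf)3 cat., MeCN, −20 °C) to give 19.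

**Further compounds**
F1 | step 2 | (5R)-5-[3-(tert-butyldimethylsilyloxy)prop-1-en-2-yl]-4,4-dimethoxy-2-methylcyclohex-2-en-1-one | C=C([C@@H]1C(OC)(OC)C=C(C)C(=O)C1)CO[Si](C)(C)C(C)(C)C
F2 | step 2 | (5R)-5-(3-hydroxyprop-1-en-2-yl)-4,4-dimethoxy-2-methylcyclohex-2-en-1-one | C=C([C@@H]1C(OC)(OC)C=C(C)C(=O)C1)CO
F3 | step 3 | (3S)-2-[(1R)-2,2-dimethoxy-4-methyl-5-oxocyclohex-3-en-1-yl]hexa-1,5-dien-3-ol | C=C([C@@H]1C(OC)(OC)C=C(C)C(=O)C1)[C@H](CC=C)O
F4 | step 10 | (3S)-2-[(1S,3S,4S,6S)-3,4-dihydroxy-4-methyl-6-[(2Z)-2-methylbut-2-enoyloxy]-2,5-dioxocyclohexyl]-6-methylhepta-1,5-dien-3-yl (2Z)-2-methylbut-2-enoate | C=C([C@@H]1C(=O)[C@@H](O)[C@](C)(O)C(=O)[C@H]1OC(=O)/C(C)=C\C)[C@H](CC=C(C)C)OC(=O)/C(C)=C\C
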